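**Retrosynthetic overview**
1. Feature: in ring A, O1 sits on C8a and the C4 carbonyl on the neighbouring C4a, and C4a is flanked by the oxygen-bearing C5. A C4a≡C8a aryne with a methoxy group at C5 is polarised so that an oxygen nucleophile bonds at C8a and the carbanion appears at C4a, ready for acylation.
2. Last disconnection: 5-OH and 6'-OH come from 5-OMe (peri to C4=O) and 6'-OBn, both released by BCl3.
3. Key disconnection: ring C is cut at C8a–O1, C4a–C4 and O1–C2, giving 3,4,5-trimethoxybenzyne (from its 2-silylaryl triflate) and the ring B arylpropiolic acid.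
4. Both partners derive from 3,4,5-trimethoxyphenol. The aryne precursor needs bromination, O-silylation and retro-Brook shift/triflation. The acid needs benzylation, formylation (C2), dibromoolefination (C3) and carboxylation (C4).
5. Ring order: rings A and B are bought as the same arene, and ring C is the only ring built, in the key step.

Key step: step 8

Remark on the chemistry: positions 2 and 6 of 3,4,5-trimethoxyphenol are equivalent, so steps 1 and 5 raise no regiochemical question. Flavone numbering is used for ring atoms throughout.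

**Aryne precursor (fragment 1)**

Step 1
Reactants: 1 3,4,5-trimethoxyphenol
Product: 2 2-bromo-3,4,5-trimethoxyphenol
Conditions: NBS (1.0 equiv), CH2Cl2, −20 °C to 0 °C, dark
Reagents that add atoms: N-bromosuccinimide, O=C1CCC(=O)N1Br
Why: Electrophilic aromatic bromination: the only two free ring positions are equivalent and each is activated by the ortho hydroxyl, an ortho methoxy and a para methoxy group, so one equivalent of NBS at low temperature should stop at the monobromide.

Step 2
Reactants: 2 2-bromo-3,4,5-trimethoxyphenol
Product: 3 (2-bromo-3,4,5-trimethoxyphenoxy)trimethylsilane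
Conditions: HN(SiMe3)2 (1.5 equiv), THF, 70 °C; evaporation in vacuo
Reagents that add atoms: hexamethyldisilazane, C[Si](C)(C)N[Si](C)(C)C
Why: Silylation of the phenol with HMDS gives only ammonia as co-product, so evaporation should leave silyl ether 3 clean enough for the organolithium step.

Step 3
Reactants: 3 (2-bromo-3,4,5-trimethoxyphenoxy)trimethylsilane
Product: 6 3,4,5-trimethoxy-2-(trimethylsilyl)phenyl trifluoromethanesulfonate, via aryllithium 4 (not isolated), via lithium silylphenoxide 5 (not isolated)
Conditions: n-BuLi (1.1 equiv), THF, −100 °C to −80 °C; then Tf2O (1.2 equiv), −100 °C to −80 °C; cold aq NaHCO3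
Reagents that add atoms: trifluoromethanesulfonic anhydride, O=S(=O)(OS(=O)(=O)C(F)(F)F)C(F)(F)F
Why: Bromine–lithium exchange is faster than attack of n-BuLi at silicon, aryllithium 4 undergoes the retro-Brook 1,3-shift of silicon from oxygen to carbon because phenoxide 5 is the far better anion, and O-triflation of 5 completes the standard access to 2-silylaryl triflates.

**Ring B acid (fragment 2)**

Step 4
Reactants: 1 3,4,5-trimethoxyphenol; 7 benzyl bromide
Product: 8 5-(benzyloxy)-1,2,3-trimethoxybenzene
Conditions: BnBr (1.1 equiv), K2CO3 (2 equiv), DMF, rt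
Reagents that add atoms: benzyl bromide, BrCc1ccccc1
Why: Williamson ether synthesis of a phenoxide with a primary benzylic bromide; the benzyl group masks the future 6'-hydroxyl through the organolithium and fluoride steps.

Step 5
Reactants: 8 5-(benzyloxy)-1,2,3-trimethoxybenzene
Product: 10 2-(benzyloxy)-4,5,6-trimethoxybenzaldehyde, via iminium chloride 9 (not isolated)
Conditions: POCl3 (1.5 equiv), DMF, 0 °C to rt; then ice-water
Reagents that add atoms: N,N-dimethylformamide, CN(C)C=O (formyl carbon); water, O (formyl oxygen)
Why: Vilsmeier–Haack formylation: the two free positions of 8 are equivalent and each lies ortho, ortho and para to alkoxy groups, so the chloroiminium ion should attack readily and hydrolysis of iminium salt 9 gives the aldehyde whose carbon becomes C2.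

Step 6
Reactants: 10 2-(benzyloxy)-4,5,6-trimethoxybenzaldehyde; 11 carbon tetrabromide
Product: 12 1-(benzyloxy)-2-(2,2-dibromoethenyl)-3,4,5-trimethoxybenzene
Conditions: CBr4 (2 equiv), PPh3 (4 equiv), CH2Cl2, 0 °C
Reagents that add atoms: carbon tetrabromide, BrC(Br)(Br)Br
Why: First stage of the Corey–Fuchs homologation (Ramirez dibromoolefination), a Wittig-type reaction of Ph3P=CBr2 that tolerates aryl ethers and benzaldehydes substituted at both ortho positions; the new carbon becomes C3.

Step 7
Reactants: 12 1-(benzyloxy)-2-(2,2-dibromoethenyl)-3,4,5-trimethoxybenzene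
Product: 15 3-[2-(benzyloxy)-4,5,6-trimethoxyphenyl]propiolic acid, via lithium acetylide 13 (not isolated), via lithium propiolate 14 (not isolated)
Conditions: n-BuLi (2.2 equiv), THF, −78 °C to 0 °C; then dry CO2 (g), −78 °C to rt; then cold 1 M aq HCl
Reagents that add atoms: carbon dioxide, O=C=O
Why: Second stage of the Corey–Fuchs reaction (bromine–lithium exchange, loss of LiBr with a 1,2-hydrogen shift of the Fritsch–Buttenberg–Wiechell type, deprotonation) gives acetylide 13, whose carboxylation with CO2 installs the future C4 and gives acid 15 after cold acidification.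

**Union and end game**

Step 8
Reactants: 6 3,4,5-trimethoxy-2-(trimethylsilyl)phenyl trifluoromethanesulfonate; 15 3-[2-(benzyloxy)-4,5,6-trimethoxyphenyl]propiolic acid
Product: 18 2-[2-(benzyloxy)-4,5,6-trimethoxyphenyl]-5,6,7-trimethoxy-4H-chromen-4-one, via 3,4,5-trimethoxybenzyne 16 (not isolated), via 2-hydroxyaryl ynone 17 (not isolated)
Conditions: 6 (1.5 equiv), CsF (4 equiv), THF (ca. 0.02 M), 125 °C, sealed vessel
Reagents that add atoms: none
Why: Fluoride removes the silyl group of 6 and triflate departs to give aryne 16, whose C5 methoxy group distorts the triple bond and stabilises negative charge on the adjacent carbon, so the carboxylate oxygen of 15 bonds to the remote carbon (C8a–O1) and the aryl anion sits at C4a, which is the regioselectivity the step needs and which the substrate itself supplies. The anion attacks the neighbouring ester carbonyl (4-exo-trig, C4a–C4) and the strained benzoxetene alkoxide collapses by breaking its O–C4 bond, which amounts to insertion of the aryne into the acyl C–O bond and delivers the phenoxide of 17. That phenoxide adds to the ynone β-carbon in a 6-endo-dig oxa-Michael closure of ring C (O1–C2), and the C3 carbanion takes up the proton that the acid brought in. The closest known reaction type is the fluoride-induced insertion of arynes into carboxylic acids, which gives 2-hydroxyaryl ketones and, with arylpropiolic acids, flavones. Two further selectivities matter: acyl transfer must outrun protonation of the aryl anion (plain O-arylation), which high dilution in weakly polar THF and heat favour, and 6-endo closure must beat 5-exo closure to the aurone skeleton, which the aprotic basic medium and heat favour. Ring B, substituted at both ortho positions, is held away from the reacting centres by the linear alkyne until the last bond forms, and no stereocentre is created.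

Step 9
Reactants: 18 2-[2-(benzyloxy)-4,5,6-trimethoxyphenyl]-5,6,7-trimethoxy-4H-chromen-4-one
Product: 20 5,6'-dihydroxy-6,7,2',3',4'-pentamethoxyflavone, via bis(dichloroboryl) ether 19 (not isolated)
Conditions: BCl3 (4 equiv), C6HMe5 (3 equiv), CH2Cl2, −78 °C to 0 °C; then cold 1 M aq HCl
Reagents that add atoms: none
Why: BCl3 ionises the aryl benzyl ether already at −78 °C while pentamethylbenzene traps the benzyl cation by Friedel–Crafts alkylation, and on warming the six-membered chelate between C4=O and the peri 5-methoxy oxygen directs chloride to that methyl group alone (chelation-directed aryl methyl ether cleavage), so the non-chelated methoxy groups should survive at or below 0 °C and hydrolysis of 19 frees both phenols.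

**Compound list**
1 | 3,4,5-trimethoxyphenol | COc1cc(O)cc(OC)c1OC | starting material
2 | 2-bromo-3,4,5-trimethoxyphenol | COc1cc(O)c(Br)c(OC)c1OC | intermediate
3 | (2-bromo-3,4,5-trimethoxyphenoxy)trimethylsilane | COc1cc(O[Si](C)(C)C)c(Br)c(OC)c1OC | intermediate
4 | [2,3,4-trimethoxy-6-(trimethylsilyloxy)phenyl]lithium | COc1cc(O[Si](C)(C)C)c([Li])c(OC)c1OC | intermediate
5 | lithium 3,4,5-trimethoxy-2-(trimethylsilyl)phenoxide | COc1cc([O-])c([Si](C)(C)C)c(OC)c1OC.[Li+] | intermediate
6 | 3,4,5-trimethoxy-2-(trimethylsilyl)phenyl trifluoromethanesulfonate | COc1cc(OS(=O)(=O)C(F)(F)F)c([Si](C)(C)C)c(OC)c1OC | intermediate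
7 | benzyl bromide | BrCc1ccccc1 | starting material
8 | 5-(benzyloxy)-1,2,3-trimethoxybenzene | COc1cc(OCc2ccccc2)cc(OC)c1OC | intermediate
9 | [2-(benzyloxy)-4,5,6-trimethoxybenzylidene]dimethyliminium chloride | COc1cc(OCc2ccccc2)c(C=[N+](C)C)c(OC)c1OC.[Cl-] | intermediate
10 | 2-(benzyloxy)-4,5,6-trimethoxybenzaldehyde | COc1cc(OCc2ccccc2)c(C=O)c(OC)c1OC | intermediate
11 | carbon tetrabromide | BrC(Br)(Br)Br | starting material
12 | 1-(benzyloxy)-2-(2,2-dibromoethenyl)-3,4,5-trimethoxybenzene | COc1cc(OCc2ccccc2)c(C=C(Br)Br)c(OC)c1OC | intermediate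
13 | {[2-(benzyloxy)-4,5,6-trimethoxyphenyl]ethynyl}lithium | COc1cc(OCc2ccccc2)c(C#C[Li])c(OC)c1OC | intermediate
14 | lithium 3-[2-(benzyloxy)-4,5,6-trimethoxyphenyl]propiolate | COc1cc(OCc2ccccc2)c(C#CC(=O)[O-])c(OC)c1OC.[Li+] | intermediate
15 | 3-[2-(benzyloxy)-4,5,6-trimethoxyphenyl]propiolic acid | OC(=O)C#Cc1c(OCc2ccccc2)cc(OC)c(OC)c1OC | intermediate
16 | 3,4,5-trimethoxybenzyne (1,2-didehydro-3,4,5-trimethoxybenzene) | COC1=C(OC)C(OC)=CC#C1 | intermediate
17 | 3-[2-(benzyloxy)-4,5,6-trimethoxyphenyl]-1-(6-hydroxy-2,3,4-trimethoxyphenyl)prop-2-yn-1-one | COc1cc(O)c(C(=O)C#Cc2c(OCc3ccccc3)cc(OC)c(OC)c2OC)c(OC)c1OC | intermediate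
18 | 2-[2-(benzyloxy)-4,5,6-trimethoxyphenyl]-5,6,7-trimethoxy-4H-chromen-4-one | COc1cc(OCc2ccccc2)c(-c2cc(=O)c3c(OC)c(OC)c(OC)cc3o2)c(OC)c1OC | intermediate
19 | 5,6'-bis(dichloroboryloxy)-6,7,2',3',4'-pentamethoxyflavone | COc1cc(OB(Cl)Cl)c(-c2cc(=O)c3c(OB(Cl)Cl)c(OC)c(OC)cc3o2)c(OC)c1OC | intermediate
20 | 5,6'-dihydroxy-6,7,2',3',4'-pentamethoxyflavone | COc1cc(O)c(-c2cc(=O)c3c(O)c(OC)c(OC)cc3o2)c(OC)c1OC | target

**Step count:** 9 steps in total. Longest linear sequence: 6 steps (steps 4, 5, 6, 7, 8, 9) from 3,4,5-trimethoxyphenol.

**Steps most likely to fail**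

Step 8. Four processes could compete.
- The aryl anion may be protonated before the acyl shift, so the sequence stops at O-arylation.
- The propiolate may lose CO2 at 125 °C.
- The phenoxide may be arylated by a second aryne.
- Closure may go 5-exo.

The fallback avoids the aryne and builds ring C by the chalcone route. It sets out from 1 and 10 and comes back at 18. Phenol 1 is C-acetylated ortho to the hydroxyl group with Ac2O and BF3·OEt2 (Friedel–Crafts/Fries type) to 1-(6-hydroxy-2,3,4-trimethoxyphenyl)ethanone F1. Claisen–Schmidt condensation of this ketone with aldehyde 10 (KOH, EtOH, rt) should give (E)-3-[2-(benzyloxy)-4,5,6-trimethoxyphenyl]-1-(6-hydroxy-2,3,4-trimethoxyphenyl)prop-2-en-1-one F2. Oxidative cyclisation with catalytic I2 in DMSO at 120–130 °C then leads to 18.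

Step 9. Three processes could compete.
- Demethylation may go too far, at the crowded central methoxy groups on C6 and C3', the former helped by the neighbouring boron aryloxide.
- An electron-rich ring may be benzylated if cation trapping is too slow.
- Ring C may open under acid and reclose onto the free 6'-hydroxyl during work-up.

The fallback separates the two unmaskings and removes the benzyl group reductively, so no benzyl cation and no excess of a strong Lewis acid is present. It sets out from 18 and comes back at 20. Hydrogenolysis (H2, 1 atm, Pd/C, EtOAc/MeOH, rt) should give 2-(6-hydroxy-2,3,4-trimethoxyphenyl)-5,6,7-trimethoxy-4H-chromen-4-one F3. The 5-methoxy group is then cleaved through its carbonyl chelate with AlCl3 in MeCN (rt to gentle heating, then dilute aq HCl) to give 20.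

Step 3. Three processes could compete.
- The aryllithium may be protonated early or the exchange may be incomplete.
- The silyl shift into the position crowded by the adjacent methoxy group may be sluggish.
- The electron-rich arylsilane may be protodesilylated during purification.

The fallback installs silicon by directed ortho-metalation instead of halogen exchange and silyl migration. It sets out from 1 and comes back at 6.
- Addition of 1 to isopropyl isocyanate (cat. Et3N, CH2Cl2) gives 3,4,5-trimethoxyphenyl isopropylcarbamate F4.
- The N–H is masked in the flask with TBSOTf/TMEDA (Et2O) as 3,4,5-trimethoxyphenyl N-(tert-butyldimethylsilyl)-N-isopropylcarbamate F5.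
- n-BuLi/TMEDA at −78 °C metalates the position between carbamate and methoxy group to the ortho-lithiated carbamate F6.
- TMSCl converts it into 3,4,5-trimethoxy-2-(trimethylsilyl)phenyl N-(tert-butyldimethylsilyl)-N-isopropylcarbamate F7.
- Work-up with aq NaHSO4 removes the N-silyl group and gives 3,4,5-trimethoxy-2-(trimethylsilyl)phenyl isopropylcarbamate F8.
- Et2NH and DBU in MeCN at 40 °C release 3,4,5-trimethoxy-2-(trimethylsilyl)phenol F9, which is triflated in the same flask with PhNTf2 to 6.

**Further compounds**
F1 | step 8 | 1-(6-hydroxy-2,3,4-trimethoxyphenyl)ethanone | COc1cc(O)c(C(C)=O)c(OC)c1OC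
F2 | step 8 | (E)-3-[2-(benzyloxy)-4,5,6-trimethoxyphenyl]-1-(6-hydroxy-2,3,4-trimethoxyphenyl)prop-2-en-1-one | COc1cc(O)c(C(=O)/C=C/c2c(OCc3ccccc3)cc(OC)c(OC)c2OC)c(OC)c1OC
F3 | step 9 | 2-(6-hydroxy-2,3,4-trimethoxyphenyl)-5,6,7-trimethoxy-4H-chromen-4-one | COc1cc(O)c(-c2cc(=O)c3c(OC)c(OC)c(OC)cc3o2)c(OC)c1OC
F4 | step 3 | 3,4,5-trimethoxyphenyl isopropylcarbamate | COc1cc(OC(=O)NC(C)C)cc(OC)c1OC
F5 | step 3 | 3,4,5-trimethoxyphenyl N-(tert-butyldimethylsilyl)-N-isopropylcarbamate | COc1cc(OC(=O)N(C(C)C)[Si](C)(C)C(C)(C)C)cc(OC)c1OC
F6 | step 3 | 2-lithio-3,4,5-trimethoxyphenyl N-(tert-butyldimethylsilyl)-N-isopropylcarbamate | COc1cc(OC(=O)N(C(C)C)[Si](C)(C)C(C)(C)C)c([Li])c(OC)c1OC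
F7 | step 3 | 3,4,5-trimethoxy-2-(trimethylsilyl)phenyl N-(tert-butyldimethylsilyl)-N-isopropylcarbamate | COc1cc(OC(=O)N(C(C)C)[Si](C)(C)C(C)(C)C)c([Si](C)(C)C)c(OC)c1OC
F8 | step 3 | 3,4,5-trimethoxy-2-(trimethylsilyl)phenyl isopropylcarbamate | COc1cc(OC(=O)NC(C)C)c([Si](C)(C)C)c(OC)c1OC
F9 | step 3 | 3,4,5-trimethoxy-2-(trimethylsilyl)phenol | COc1cc(O)c([Si](C)(C)C)c(OC)c1OC
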